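The route rests on cutting the cyclohexene of the bridged-lactone half at C3a–C4 and C7–C7a: a Diels–Alder reaction of a bought (S)-butenolide (C3a=C7a) with (E)-1-silyloxybutadiene. In one operation it closes that ring, forms C3a–C4 and C7–C7a and relays the C3 stereocentre to C3a and C7a (cis-fused lactone, diene anti to the C3 substituent). The feature used is the γ-lactone ring (C1, O2, C3, C3a, C7a) fused cis to the six-membered ring at C3a–C7a. The C7 oxygen then moves the alkene to C6=C7; C3 and C7a are later bridged by a two-carbon unit, which carries the butylidenephthalide ring.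

Key step: step 2

Remark on numbering: unprimed locants belong to the bridged-lactone half (C1 lactone C=O, O2, C3 oxygen-bearing bridgehead, C3a one-carbon bridge, C4–C7 cyclohexene, C7a quaternary bridgehead, C8–C11 butanoyl). Primed locants belong to the butylidenephthalide half (C1′ C=O, O2′, C3′, C3a′, C4′–C7′, C7a′, C8′–C11′ butylidene). The halves are joined by C3–C6′ and C7a–C7′. "Exo" means syn to the C3a bridge of the 2-oxabicyclo[2.2.1]heptan-3-one, "endo" syn to the lactone bridge.

Remark on configuration: as written, the target has C5′ exo on C6′ and C7a′ endo on C7′, so the primed cyclohexene is trans-fused to the bicycle, and C4 lies on the lactone side of C3a. The route is planned for this isomer; the trans fusion is strained, which is why the last carbocycle is closed by an irreversible step.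

Step 1
Reactants: 1 (S)-5-(hydroxymethyl)furan-2(5H)-one; 2 tert-butyl(chloro)dimethylsilane
Product: 3 (S)-5-{[tert-butyl(dimethyl)silyl]oxymethyl}furan-2(5H)-one
Conditions: imidazole, DMF, 0 °C to rt
Reagents that add atoms: tert-butyl(chloro)dimethylsilane, CC(C)(C)[Si](C)(C)Cl
Why: O-silylation of the primary alcohol (silyl ether protection) keeps the hydroxyl out of the cycloaddition and the Mitsunobu step; the bought stereocentre is untouched.

Step 2
Reactants: 3 silyl-protected butenolide; 4 (E)-1-(trimethylsilyloxy)buta-1,3-diene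
Product: 6 cis-fused 7-hydroxy-3a,4,7,7a-tetrahydro lactone (both C7 epimers), via silyl ether cycloadduct 5 (not isolated)
Conditions: toluene, BHT (cat.), 150 °C, sealed tube; then 0.5 M HCl, THF, 0 °C
Reagents that add atoms: (E)-1-(trimethylsilyloxy)buta-1,3-diene, C=C/C=C/O[Si](C)(C)C
Why: Thermal [4+2] cycloaddition (Diels–Alder reaction of a 1-oxygenated butadiene with a γ-substituted butenolide): the diene adds suprafacially across C3a=C7a, so C3a–C4 and C7–C7a form in one concerted six-membered ring closure and the lactone/cyclohexene fusion must be cis. The bought C3 stereocentre controls both new centres, C3a and C7a, because the diene approaches the butenolide face opposite the silyloxymethyl group. The regiochemistry needed is unsubstituted diene terminus to C3a and oxygenated terminus to C7a; it should follow from the match of the largest HOMO coefficient of the 1-silyloxydiene (remote terminus) with the largest LUMO coefficient of the lactone (β-carbon C3a). The endo/exo outcome at C7 does not matter, since C7 becomes sp2 in step 3. The dilute acid only removes the labile trimethylsilyl group and leaves the primary silyl ether.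

Step 3
Reactants: 6 allylic alcohol
Product: 9 (3S,3aS,7aR)-3-(silyloxymethyl)-3a,4,5,7a-tetrahydro-2-benzofuran-1(3H)-one, via sulfonylhydrazine 7 (not isolated), via allylic diazene 8 (not isolated)
Conditions: PPh3, DEAD, 2-nitrobenzenesulfonylhydrazide, N-methylmorpholine, THF, −30 °C to rt
Reagents that add atoms: none
Why: Mitsunobu substitution of the allylic alcohol by the sulfonylhydrazide, loss of sulfinic acid and retro-ene loss of N2 from the monoalkyl diazene (reductive 1,3-transposition of an allylic alcohol) should deliver hydrogen to C5 and move the alkene to C6=C7; no stereocentre is made.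

Step 4
Reactants: 9 silyl ether
Product: 10 (3S,3aS,7aR)-3-(hydroxymethyl)-3a,4,5,7a-tetrahydro-2-benzofuran-1(3H)-one
Conditions: HF·pyridine, pyridine, THF, 0 °C to rt
Reagents that add atoms: none
Why: Fluoride cleavage of the silyl ether under buffered acidic conditions, chosen so that no base moves the β,γ-alkene into conjugation; stereocentres untouched.

Step 5
Reactants: 10 primary alcohol
Product: 11 (3S,3aS,7aR)-3-formyl-3a,4,5,7a-tetrahydro-2-benzofuran-1(3H)-one
Conditions: Dess–Martin periodinane, CH2Cl2, rt
Reagents that add atoms: none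
Why: Dess–Martin oxidation of the primary alcohol under neutral conditions; the aldehyde is used crude because C3 is now epimerisable, which is harmless since C3 is reset in step 8.

Step 6
Reactants: 11 aldehyde; 12 n-propylmagnesium bromide
Product: 13 3-(1-hydroxybutyl) lactone (carbinol epimers)
Conditions: n-PrMgBr, THF, −78 °C; aqueous NH4Cl
Reagents that add atoms: n-propylmagnesium bromide, CCC[Mg]Br
Why: Grignard addition to the aldehyde, which at −78 °C should be much faster than attack on the lactone; the carbinol centre forms without control and is removed in step 7.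

Step 7
Reactants: 13 secondary alcohol
Product: 14 (3S,3aS,7aR)-3-butanoyl-3a,4,5,7a-tetrahydro-2-benzofuran-1(3H)-one
Conditions: Dess–Martin periodinane, CH2Cl2, rt
Reagents that add atoms: none
Why: Dess–Martin oxidation gives the butanoyl ketone, which makes C3–H (α to the ketone and to the lactone oxygen) the most acidic position for step 8.

Step 8
Reactants: 14 keto lactone; 15 methyl 2-bromoacrylate
Product: 16 methyl 2-bromo-3-[(3R,3aS,7aR)-3-butanoyl-1-oxo-1,3,3a,4,5,7a-hexahydro-2-benzofuran-3-yl]propanoate (bromide epimers)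
Conditions: Cs2CO3 (0.2 equiv), MeCN, 0 °C
Reagents that add atoms: methyl 2-bromoacrylate, C=C(Br)C(=O)OC
Why: Michael addition of the C3 enolate to the bromoacrylate; the acceptor should enter from the convex face opposite the cyclohexene, which sets the C3 quaternary centre with the butanoyl group on the cyclohexene side (the bromide centre is uncontrolled and is consumed in step 10).

Step 9
Reactants: 16 bromo ester ketone; 17 tert-butyldimethylsilyl trifluoromethanesulfonate
Product: 18 tert-butyldimethylsilyl enol ether of 16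
Conditions: Et3N, CH2Cl2, −78 to 0 °C
Reagents that add atoms: tert-butyldimethylsilyl trifluoromethanesulfonate, CC(C)(C)[Si](C)(C)OS(=O)(=O)C(F)(F)F
Why: Soft enolisation and O-silylation turn the butanoyl ketone into its silyl enol ether (only C9 can enolise, C3 being quaternary), which keeps a competing ketone enolate out of steps 10 to 13; no stereocentre is affected.

Step 10
Reactants: 18 silyl enol ether bromo ester
Product: 19 bridged tricyclic lactone methyl ester (C7′ epimers)
Conditions: LiN(SiMe3)2, THF/DMPU, −78 to 0 °C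
Reagents that add atoms: none
Why: Intramolecular enolate alkylation (5-exo-tet SN2 of the C7a lactone enolate on the α-bromo ester, completing a Michael-initiated ring closure) should form C7a–C7′ and the 2-oxabicyclo[2.2.1]heptan-3-one; the arm and C7a–H lie on the same face, so the ring can close only there and C7a keeps its configuration.

Step 11
Reactants: 19 bridged ester
Product: 21 bridged C6′=C7′ enoate, via selenide 20 (not isolated)
Conditions: LiN(i-Pr)2, THF, −78 °C; PhSeBr; then mCPBA (1.0 equiv), CH2Cl2, −78 °C to rt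
Reagents that add atoms: none
Why: α-Selenenylation of the only enolisable position (the C7′ ester) and selenoxide syn-elimination with a C6′ hydrogen give the strained bicyclic enoate; no new stereocentre.

Step 12
Reactants: 21 bicyclic enoate; 22 vinylmagnesium bromide
Product: 24 6′-exo-vinyl 7′-endo-ester, via silyl ketene acetal 23 (not isolated)
Conditions: CH2=CHMgBr, CuBr·SMe2 (20 mol%), Me3SiCl, THF, −78 to −40 °C; then AcOH, −78 °C; aqueous NH4Cl
Reagents that add atoms: vinylmagnesium bromide, C=C[Mg]Br
Why: Copper-catalysed conjugate addition of the vinyl Grignard reagent should occur on the exo face (the C3a bridge turns only its hydrogen toward the alkene) and set C6′; protonation of the ketene acetal from the same exo face then puts the ester endo, trans to the vinyl group, which is also the more stable arrangement.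

Step 13
Reactants: 24 vinyl ester; 25 hexan-2-one
Product: 27 β-diketone with free butanoyl ketone, via silyl enol ether diketone 26 (not isolated)
Conditions: hexan-2-one (3 equiv), LiN(i-Pr)2 (2.9 equiv), THF, −78 °C; add 24, −78 to 0 °C; then 1 M HCl, THF, rt
Reagents that add atoms: hexan-2-one, CCCCC(C)=O
Why: Crossed Claisen condensation: the kinetic methyl enolate of hexan-2-one acylates at the methyl ester and formation of the β-diketonate drives it, the ketone enolate being too weak a base to epimerise C7′; the acidic quench hydrolyses the silyl enol ether.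

Step 14
Reactants: 27 butenyl β-diketone
Product: 28 trans-fused 2-pentanoylcyclohexanone (C3a′ enolisable)
Conditions: PdCl2(MeCN)2 (10 mol%), 1,4-dioxane, rt
Reagents that add atoms: none
Why: Palladium-catalysed intramolecular hydroalkylation of an unactivated alkene by a β-diketone: the enol carbon C3a′ attacks the terminal carbon C4′ of the alkene bound to divalent palladium (6-endo), and palladium leaves by β-hydride elimination, reinsertion and protonolysis; the neutral, irreversible C–C bond formation leaves the trans-disposed C6′ and C7′ untouched, so the ring closes trans-fused.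

Step 15
Reactants: 28 β-diketone; 29 trifluoromethanesulfonic anhydride
Product: 30 ring enol triflate (C7a′–OTf, C7a′=C3a′)
Conditions: NaH (1.0 equiv), Et2O, 0 °C; Tf2O, −78 to 0 °C
Reagents that add atoms: trifluoromethanesulfonic anhydride, O=S(=O)(OS(=O)(=O)C(F)(F)F)C(F)(F)F
Why: O-sulfonylation of the sodium β-diketonate; triflation is expected on the ring oxygen because a 2-acylcyclohexanone is enolised into the ring, giving the (Z)-β-triflyloxy enone and making C7′ non-epimerisable.

Step 16
Reactants: 30 enol triflate; 31 carbon monoxide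
Product: 32 target compound
Conditions: PdCl2(PPh3)2 (5 mol%), CO (1 atm), Et3N, DMF, 60 °C
Reagents that add atoms: carbon monoxide, [C-]#[O+]
Why: Palladium-catalysed carbonylative lactonisation: zerovalent palladium inserts into the vinyl triflate, CO inserts, and the acylpalladium is trapped by the enolate oxygen of the pentanoyl ketone to close the butenolide; the (Z)-butylidene isomer, with the propyl group turned away from C4′, should be favoured.

Compound list
1 | (S)-5-(hydroxymethyl)furan-2(5H)-one | O=C1C=C[C@@H](CO)O1 | starting material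
2 | tert-butyl(chloro)dimethylsilane | CC(C)(C)[Si](C)(C)Cl | starting material
3 | (S)-5-{[tert-butyl(dimethyl)silyl]oxymethyl}furan-2(5H)-one | O=C1C=C[C@@H](CO[Si](C)(C)C(C)(C)C)O1 | intermediate
4 | (E)-1-(trimethylsilyloxy)buta-1,3-diene | C=C/C=C/O[Si](C)(C)C | starting material
5 | (3S,3aS,7aS)-3-{[tert-butyl(dimethyl)silyl]oxymethyl}-7-(trimethylsilyloxy)-3a,4,7,7a-tetrahydro-2-benzofuran-1(3H)-one, cis-fused, both C7 epimers | O=C1O[C@H](CO[Si](C)(C)C(C)(C)C)[C@H]2CC=CC(O[Si](C)(C)C)[C@@H]12 | intermediate (not isolated)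
6 | (3S,3aS,7aS)-3-{[tert-butyl(dimethyl)silyl]oxymethyl}-7-hydroxy-3a,4,7,7a-tetrahydro-2-benzofuran-1(3H)-one, cis-fused, both C7 epimers | O=C1O[C@H](CO[Si](C)(C)C(C)(C)C)[C@H]2CC=CC(O)[C@@H]12 | intermediate
7 | N-(2-nitrophenylsulfonyl)-N-allyl hydrazine at C7 of the lactone (Mitsunobu adduct, C7 epimers) | O=C1O[C@H](CO[Si](C)(C)C(C)(C)C)[C@H]2CC=CC(N(N)S(=O)(=O)c3ccccc3[N+](=O)[O-])[C@@H]12 | intermediate (not isolated)
8 | C7 monoalkyl diazene of the lactone | O=C1O[C@H](CO[Si](C)(C)C(C)(C)C)[C@H]2CC=CC(N=N)[C@@H]12 | intermediate (not isolated)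
9 | (3S,3aS,7aR)-3-{[tert-butyl(dimethyl)silyl]oxymethyl}-3a,4,5,7a-tetrahydro-2-benzofuran-1(3H)-one | O=C1O[C@H](CO[Si](C)(C)C(C)(C)C)[C@H]2CCC=C[C@@H]12 | intermediate
10 | (3S,3aS,7aR)-3-(hydroxymethyl)-3a,4,5,7a-tetrahydro-2-benzofuran-1(3H)-one | O=C1O[C@H](CO)[C@H]2CCC=C[C@@H]12 | intermediate
11 | (3S,3aS,7aR)-3-formyl-3a,4,5,7a-tetrahydro-2-benzofuran-1(3H)-one | O=C1O[C@H](C=O)[C@H]2CCC=C[C@@H]12 | intermediate
12 | n-propylmagnesium bromide | CCC[Mg]Br | starting material
13 | (3S,3aS,7aR)-3-(1-hydroxybutyl)-3a,4,5,7a-tetrahydro-2-benzofuran-1(3H)-one, carbinol epimers | O=C1O[C@H](C(O)CCC)[C@H]2CCC=C[C@@H]12 | intermediate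
14 | (3S,3aS,7aR)-3-butanoyl-3a,4,5,7a-tetrahydro-2-benzofuran-1(3H)-one | O=C1O[C@H](C(=O)CCC)[C@H]2CCC=C[C@@H]12 | intermediate
15 | methyl 2-bromoacrylate | C=C(Br)C(=O)OC | starting material
16 | methyl 2-bromo-3-[(3R,3aS,7aR)-3-butanoyl-1-oxo-1,3,3a,4,5,7a-hexahydro-2-benzofuran-3-yl]propanoate, bromide epimers | O=C1O[C@@](CC(Br)C(=O)OC)(C(=O)CCC)[C@H]2CCC=C[C@@H]12 | intermediate
17 | tert-butyldimethylsilyl trifluoromethanesulfonate | CC(C)(C)[Si](C)(C)OS(=O)(=O)C(F)(F)F | starting material
18 | tert-butyldimethylsilyl enol ether of 16 (C8=C9, geometry not controlled) | O=C1O[C@@](CC(Br)C(=O)OC)(C(=CCC)O[Si](C)(C)C(C)(C)C)[C@H]2CCC=C[C@@H]12 | intermediate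
19 | bridged tricyclic lactone: 2-oxabicyclo[2.2.1]heptan-3-one (C1, O2, C3, C3a bridge, C7a, C7′, C6′) with the C4–C7 cyclohexene fused at C3a–C7a on the lactone side, 1-(silyloxy)but-1-enyl on C3, CO2Me on C7′ (epimers) | COC(=O)C1C[C@@]2(C(=CCC)O[Si](C)(C)C(C)(C)C)OC(=O)[C@@]13C=CCC[C@H]23 | intermediate
20 | C7′ phenylselenide of 19 | COC(=O)C1([Se]c4ccccc4)C[C@@]2(C(=CCC)O[Si](C)(C)C(C)(C)C)OC(=O)[C@@]13C=CCC[C@H]23 | intermediate (not isolated)
21 | bridged tricyclic enoate: C6′=C7′ alkene of 19 with CO2Me on C7′ | COC(=O)C1=C[C@@]2(C(=CCC)O[Si](C)(C)C(C)(C)C)OC(=O)[C@@]13C=CCC[C@H]23 | intermediate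
22 | vinylmagnesium bromide | C=C[Mg]Br | starting material
23 | trimethylsilyl ketene acetal of 24 (C7′=C(OMe)OSiMe3, 6′-exo-vinyl) | COC(O[Si](C)(C)C)=C1[C@H](C=C)[C@@]2(C(=CCC)O[Si](C)(C)C(C)(C)C)OC(=O)[C@@]13C=CCC[C@H]23 | intermediate (not isolated)
24 | bridged tricyclic lactone with 6′-exo-vinyl and 7′-endo-CO2Me (trans), silyl enol ether on C3 | COC(=O)[C@H]1[C@H](C=C)[C@@]2(C(=CCC)O[Si](C)(C)C(C)(C)C)OC(=O)[C@@]13C=CCC[C@H]23 | intermediate
25 | hexan-2-one | CCCCC(C)=O | starting material
26 | 7′-endo-(3-oxoheptanoyl) 6′-exo-vinyl lactone, silyl enol ether still on C3 | CCCCC(=O)CC(=O)[C@H]1[C@H](C=C)[C@@]2(C(=CCC)O[Si](C)(C)C(C)(C)C)OC(=O)[C@@]13C=CCC[C@H]23 | intermediate (not isolated)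
27 | 7′-endo-(3-oxoheptanoyl) 6′-exo-vinyl lactone with butanoyl on C3 | CCCCC(=O)CC(=O)[C@H]1[C@H](C=C)[C@@]2(C(=O)CCC)OC(=O)[C@@]13C=CCC[C@H]23 | intermediate
28 | tetracyclic β-diketone: cyclohexanone (C7a′=O, C3a′ bearing pentanoyl, C4′, C5′) trans-fused at C6′–C7′ to the bridged lactone (C5′ exo, C7a′ endo), butanoyl on C3; C3a′ enolisable | CCCCC(=O)C1CC[C@H]2[C@H](C1=O)[C@@]13C=CCC[C@@H]1[C@]2(C(=O)CCC)OC3=O | intermediate
29 | trifluoromethanesulfonic anhydride | O=S(=O)(OS(=O)(=O)C(F)(F)F)C(F)(F)F | starting material
30 | enol triflate of 28: C7a′(OTf)=C3a′–C3′(=O)Bu | CCCCC(=O)C1=C(OS(=O)(=O)C(F)(F)F)[C@H]2[C@H](CC1)[C@@]1(C(=O)CCC)OC(=O)[C@@]23C=CCC[C@H]13 | intermediate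
31 | carbon monoxide | [C-]#[O+] | starting material
32 | target: (Z)-butylidene butenolide trans-fused through C6′–C7′ to the 3-butanoyl-2-oxabicyclo[2.2.1]heptan-3-one lactone carrying the cis-fused C6=C7 cyclohexene | CCC/C=C1\OC(=O)C2=C1CC[C@H]1[C@H]2[C@@]23C=CCC[C@@H]2[C@]1(C(=O)CCC)OC3=O | target

Total steps: 16. Longest linear sequence: 16 steps (1 to 32).

Steps most likely to fail

Step 14. The cyclisation has to build the strain of a ring trans-fused to the bicyclo[2.2.1] core, so alkene isomerisation by palladium hydride or cyclisation through the butanoyl enol may outrun the 6-endo attack. The fallback sets out from 27 and closes the ring by an SN2 displacement instead. Hydroboration of the vinyl group with 9-BBN and oxidation with NaBO3·4H2O should give the primary alcohol F1. Treatment with I2, PPh3 and imidazole gives the primary iodide F2. Cs2CO3 in MeCN then alkylates the β-diketone carbon C3a′ at C4′ (6-exo-tet) and comes back to the route at 28.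

Step 10. The base may deprotonate the α-bromo ester instead of C7a–H, and SN2 closure at a secondary centre to a strained bicycle may lose to elimination of HBr or to attack of the bromo-ester enolate on the lactone carbonyl. The fallback sets out from 14 and forms C7a–C7′ by cross-coupling. Addition–elimination of the C3 enolate on methyl (Z)-2,3-dibromoacrylate (Cs2CO3, MeCN) should give the (Z)-α-bromo enoate ketone F3. TBSOTf and Et3N convert it into the silyl enol ether F4. Intramolecular palladium-catalysed α-alkenylation of the lactone enolate (Pd2(dba)3, P(t-Bu)3, LiN(SiMe3)2, toluene) then closes the bicycle with the C6′=C7′ alkene in place and comes back at 21; steps 8 to 11 are bypassed.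

Step 3. The Mitsunobu-activated C7 oxygen is β to the lactone carbonyl, so elimination toward the acidic C7a–H may compete with displacement by the sulfonylhydrazide. The fallback sets out from 6 and goes through the ketone. Oxidation with MnO2 should give the enone F5. Condensation with TsNHNH2 gives the tosylhydrazone F6. Catecholborane, then NaOAc, reduces the C=N bond; loss of sulfinate and N2 from the allylic diazene shifts the alkene to C6=C7 and comes back at 9.

Further compounds
F1 | step 14 | 6′-exo-(2-hydroxyethyl) analogue of 27 | CCCCC(=O)CC(=O)[C@H]1[C@H](CCO)[C@@]2(C(=O)CCC)OC(=O)[C@@]13C=CCC[C@H]23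
F2 | step 14 | 6′-exo-(2-iodoethyl) analogue of 27 | CCCCC(=O)CC(=O)[C@H]1[C@H](CCI)[C@@]2(C(=O)CCC)OC(=O)[C@@]13C=CCC[C@H]23
F3 | step 10 | methyl (Z)-2-bromo-3-[(3aS,7aR)-3-butanoyl-1-oxo-1,3,3a,4,5,7a-hexahydro-2-benzofuran-3-yl]prop-2-enoate (C3 configured as in 16) | O=C1O[C@@](/C=C(\Br)C(=O)OC)(C(=O)CCC)[C@H]2CCC=C[C@@H]12
F4 | step 10 | tert-butyldimethylsilyl enol ether of F3 | O=C1O[C@@](/C=C(\Br)C(=O)OC)(C(=CCC)O[Si](C)(C)C(C)(C)C)[C@H]2CCC=C[C@@H]12
F5 | step 3 | cis-fused 3-{[tert-butyl(dimethyl)silyl]oxymethyl}-3a,7a-dihydro-2-benzofuran-1,7(3H,4H)-dione (C7 ketone, C5=C6) | O=C1O[C@H](CO[Si](C)(C)C(C)(C)C)[C@H]2CC=CC(=O)[C@@H]12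
F6 | step 3 | C7 tosylhydrazone of F5 | O=C1O[C@H](CO[Si](C)(C)C(C)(C)C)[C@H]2CC=CC(=NNS(=O)(=O)c3ccc(C)cc3)[C@@H]12
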